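**Reading time.** At 4.0 d the red flask is read and a choice is made. The amber run differs from it in temperature.

| flask | substrate | solid reagent | temperature | remark | time |
|---|---|---|---|---|---|
| red | 2 M | 1.1 equiv | 25 °C | the very flask that is asked about, followed so far |  |
| amber | 2 M | 1.1 equiv | 31 °C | run made earlier |  |
| flask | 2.0 M | 1.10 equiv | 25 °C |  | 4.0 d |

| run | time / h | target / % | substrate / % |
|---|---|---|---|
| red | 6.00 | 5.1 | 79.3 |
| red | 20.0 | 13.8 | 34.4 |
| red | 40.0 | 19.2 | 3.4 |
| red | 60.0 | 16.7 | 3.3 |
| red | 72.0 | 17.8 | 0.7 |
| amber | 6.00 | 9.9 | 76.3 |
| amber | 20.0 | 20.2 | 24.4 |
| amber | 40.0 | 25.4 | 1.7 |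
| amber | 60.0 | 25.4 | 0.3 |
| amber | 72.0 | 23.2 | 0 |

(readings scatter by 1 percentage point)

- north: at 4.0 d raise the temperature by 15 K, then wait 30 h
- east: change nothing and wait 30 h more
- south-east: at 4.0 d take out 90% of the target then present, then wait 30 h

- solid reagent is a solid; its amount is given per volume of the solution
- removed target is counted in
- at the start none of the solid reagent is in solution

- target, in percent of the substrate first charged, at 4.0 d
- what to do for the largest gain in target; "none" if nothing gains more than 2 percentage points (north / east / south-east / none)
- target present, with what was taken out counted in, in percent of the substrate first charged, after east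
- target present, with what was taken out counted in, in percent of the substrate first charged, after south-east

**Main step.** With substrate going straight to target, target would equal the converted fraction. In the red flask at 72.0 h that fraction is 99.3%, but target reads 17.8%.

**Slow supply.** The logarithmic slope read from the red substrate readings grows from 0.0597 h⁻¹ to 0.116 h⁻¹, which a first-order loss with a constant rate constant does not do. Solid reagent entering solution gradually fits this. In this reckoning the addition moves the timing of the conversion, and the red converted fraction read at 72.0 h remains 99.3%.

**Unread forms.** In the red flask at 72.0 h, 81.5% of the charge is therefore neither substrate nor target, and this reckoning places it in forms not read. Over the last 3 red readings, the target share, target per converted substrate, is 18.4%; amber reads 24.8%, more than red. These readings leave kinetic against thermodynamic control open, and this reckoning assumes an equilibrium among the forms.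

For the red flask it gives 18.2% now, and east adds 0.13 percentage points. Amber multiplies the target odds by 1.47; scaled to 15 K, north reaches a share of 37.1%. South-east lets the remaining forms divide again, giving 31.6% counted. North leads.

**The forecast.** It gives 17.5% (15.5% to 19%), 17.3% after east, 17.6% after south-east, and best none: “With no substrate left, waiting, heating or removing target should gain almost nothing.” It differs from this reckoning on the choice and on south-east.

**The result.** The flask gives 18.1%, 18.1% after east and 31.3% after south-east. The best choice is north, gaining 19 points against 13 points for south-east. The relaxation half-life of intermediate and target by this step alone, both ways together, is 0.919 h, short against the time of reading. With this flask's 18.1% and 1.40% of substrate, the target share gives 31.4% after south-east.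

    substrate + partner → intermediate + by-product (k = 1.67 × 10⁻⁴ L mol⁻¹ s⁻¹, Ea = 75.0 kJ mol⁻¹)
    intermediate ⇌ target (K = 0.807, k = 9.36 × 10⁻⁵ s⁻¹, Ea = 104 kJ mol⁻¹, ΔH = 38.0 kJ mol⁻¹)
    intermediate ⇌ isomer of the product (K = 2.60, k = 5.89 × 10⁻⁵ s⁻¹, Ea = 101 kJ mol⁻¹, ΔH = −18.0 kJ mol⁻¹)
    2 partner → self-condensation product (k = 3.32 × 10⁻⁵ L mol⁻¹ s⁻¹, Ea = 59.0 kJ mol⁻¹)
    solid reagent ⇌ partner, rate k5*(cs5 - [partner]) while solid is left; crystals form when [partner] > cs5 (solubility = 0.840 M, k = 2.86 × 10⁻⁵ s⁻¹)
    (constants at 25 °C)

**Second flask.** A neighbour flask, charged with 0.660 equiv, ends with 0% of its solid reagent, here the limiting reagent, and 36% of its substrate still free. The target share then gives 11.8%; the computed value is 11.8%.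

The numbers in the tables are calculated on assumed constants; noise was put on by code.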